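## The problem

Compound 19, (3R,4R)-3,4-bis[(S)-hydroxy(4-hydroxy-3-methoxyphenyl)methyl]oxolane, is a C2-symmetric 9,9′-epoxylignan. In the lignan numbering used here the oxolane methylenes are C9 and C9′, the ring methines C8 and C8′, and the exocyclic carbinol carbons C7 and C7′; the four contiguous stereocentres are 7S, 8R, 8′R, 7′S. The trans relation of C8 and C8′ is the stable one whenever one of these carbons is enolisable and can be left to equilibration. The real task is to set each carbinol centre relative to its ring neighbour, the same 1,2-relation twice, and to bring in the absolute configuration once. All four oxygens can close five-membered ethers: O7 reaches C9′ as easily as O9 does, so the benzylic oxygens must be masked when the oxolane is closed. The p-hydroxybenzylic alcohols ionise to quinone methides under acid and are cleaved by hydrogenolysis, and the guaiacol rings are easily oxidised, so the last steps must be neutral and non-reductive. The enabling feature is the unit C7–C8–C8′: with C7′ raised to a ketone and C9′ to a carboxyl carbon it is a donor–acceptor cyclopropane, with the guaiacyl ring on C7 as donor and two carbonyl groups on C8′ as acceptors, and O9 can be the ester oxygen that ties carbene to alkene. One intramolecular carbene addition to a Z-cinnamyl ester can therefore form C8–C8′, a temporary C7–C8′ bond and a lactone ring, and an oxygen nucleophile can then break the temporary bond at C7 with inversion.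

## Retrosynthesis

**19 ⇒ 18.** No skeletal bond is cut; four O–Si bonds are added. Carrying all four hydroxyls as tert-butyldimethylsilyl ethers allows one buffered fluoride treatment at the end, which is the mildest exit for two p-hydroxybenzylic alcohols. Benzyl ethers on the phenols were set aside because their hydrogenolysis endangers the benzylic C–O bonds.

**18 ⇒ 16 (through 17) ⇒ 15.** The O–C9′ bond of the oxolane is cut, giving the C2-symmetric diol 16 with two homotopic primary hydroxyls; its monotosylate 17 closes the ring. Cutting an ether bond is preferred to building the ring by C–C bond formation because the ring carbons are then free to come from a lactone. The lactone 15 holds C9′ at the acid level, where it has done its work as acceptor and as chelating group. The forward reaction needs only that O7 and O7′ are already silylated, so that neither can close a 2-aryloxolane.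

**15 ⇒ 14 ⇒ 13.** The C7′–H bond is cut: the second carbinol comes from the aryl ketone of 13. The neighbouring cut, an aldol C7′–C8′ bond, would add a fragment coupling and a second diastereoselection. Here the carbon is already in place and the lactone carbonyl next to the ketone offers a zinc chelate. The forward reduction must deliver hydride to one face of the ketone, and the lactone is kept until then for that reason.

**13 ⇒ 12 ⇒ 11.** The C7–O bond is cut and C7 is reconnected to C8′, which gives the bicyclic donor–acceptor cyclopropane 11. This turns an open-chain 1,2-relation (C7/C8) into the cis/trans geometry of a three-membered ring, set by alkene geometry and read out by inversion. The precursor has three stereocentres locked in a rigid bicycle. The forward reaction must attack the benzylic carbon from the back before the electron-rich benzylic centre ionises; silylating 12 to 13 straight away keeps the new hydroxyl from adding to the ketone or to the lactone carbonyl.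

**11 ⇒ 10.** The C8–C8′ and C7–C8′ bonds are cut together, leaving the achiral Z-cinnamyl α-diazo-β-keto ester 10. An intermolecular cyclopropanation would give neither the lactone nor reliable diastereocontrol, and a Michael-initiated ring closure would need a preformed stereocentre. The intramolecular carbene addition closes both rings, fixes the relative configuration through the alkene geometry and leaves only the alkene face to a chiral catalyst. All stereochemical information of the route enters here.

**10 ⇒ 9 ⇒ 7 + 4 (through 8).** The diazo group comes from diazo transfer to β-keto ester 9. The ester C–O bond is cut to the acyl Meldrum's acid 7 and the Z-allylic alcohol 4; on heating, 7 gives aroylketene 8, which the alcohol captures. This acylation is neutral, which suits a Z-cinnamyl alcohol and aryl silyl ethers better than transesterification.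

**7 ⇒ 5 + 6; 5 ⇒ 1; 4 ⇒ 3 ⇒ 1 + 2.** Both aromatic halves come from aldehyde 1. Oxidation gives acid 5, which acylates Meldrum's acid 6. A Z-selective olefination with phosphonate 2 gives enoate 3, and reduction gives alcohol 4. The alkyne semihydrogenation route to 4 was not chosen because it needs a second aromatic starting material.

## Roads not taken

**Alternative 1:** The cut runs through C8–C9 and C8′–C9′, so the oxolane comes from a C–O–C dipole and a fumaric acid derivative.
- Forward key step: CsF strips silicon and chloride from chloromethyl (trimethylsilyl)methyl ether A2 to give the parent carbonyl ylide. This adds suprafacially to fumaroyl bis(bornane-10,2-sultam) A1 and gives the trans-oxolane-3,4-dicarbonyl bis(sultam) A3. Aryl-metal addition would lead to the 3,4-diaroyloxolane A4, and a double ketone reduction to the carbinols.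
- Merits: the ring and both ring stereocentres form in one step, trans is inherited from the fumarate, and the C2 symmetry is used fully. The oxolane exists before any hydroxyl does, so the choice between ether closures never arises. About six steps.
- Weak points: the unstabilised ylide is small and short-lived, so face discrimination by the sultams is not assured. The carbinol centres are made afterwards from A4, where only the adjacent ring methine and a possible chelate to the ring oxygen can steer hydride, and the sense must be right twice. Two equivalents of auxiliary are consumed.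
- Comparison: this road is shorter and is better on the ether question. The chosen plan sets against it that C7 comes from a stereospecific sequence (alkene geometry, then inversion), that its one ketone reduction has a lactone carbonyl to chelate, and that the absolute configuration comes from a catalyst.

**Alternative 2:** The cut is at C7–C8 and C7′–C8′, made by sigmatropic shifts.
- Forward key step: the bis(benzyl) ether A5 of (2Z,4Z)-hexa-2,4-diene-1,6-diol would be lithiated at a benzylic carbon with t-BuLi and a chiral bis(oxazoline). Two successive [2,3]-Wittig shifts would give the 1,4-diaryl-2,3-divinylbutane-1,4-diol A6 with all four stereocentres; the vinyl groups would then be cleaved to the C9 and C9′ alcohols.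
- Merits: one operation on an achiral, symmetric precursor. The carbinols appear before the primary alcohols, so they can be silylated first, and the end game equals that of the chosen plan. About nine or ten steps.
- Weak points: deprotonation of an electron-rich benzyl ether competes with ortho-lithiation next to the methoxy and silyloxy groups and with the [1,2]-shift. The second shift takes place in a chiral alkoxide that may or may not match the ligand. The transfer from Z geometry to syn products is less strict for aryl-stabilised carbanions.
- Comparison: it is shorter on paper and equal in the end game. It asks for three selectivities in one flask, whereas the chosen plan spreads them over steps 7, 8 and 10, each with its own control element.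

**Alternative 3:** The cut is the central C8–C8′ bond, as in lignan biosynthesis.
- Forward key step: one-electron oxidation (FeCl3/O2 or Ag2O) of a ferulic amide with a chiral auxiliary, for example ethyl N-feruloylalaninate A7 (enantiomer chosen for the configuration of A8), gives phenoxyl radicals that couple at their β-carbons. Each amide oxygen then adds to the opposite quinone methide, and the two rings hydrolyse to the exo,exo-dilactone A8.
- Merits: it is the shortest road. The central bond and four stereocentres arise at once, and the cis-fused dilactone has the relative configuration of 19 once it is reduced and re-closed between C9 and C9′. The materials are cheap.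
- Weak points: radical coupling also gives β–5 and β–O–4 isomers, and a remote auxiliary controls the face of a radical–radical coupling only weakly. Most serious for this target, reduction of A8 frees all four hydroxyls at once, beside free phenols. The benzylic oxygens cannot be masked before the primary ones exist, and closure then tends towards the 7,9′-linked ethers unless a protect–deprotect detour is added.
- Comparison: in step count and in the directness of the C8–C8′ bond it is better. The chosen plan sets against it catalyst-controlled absolute configuration and an order of events in which each carbinol oxygen is silylated as it appears, before C9 and C9′ are alcohols.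

Key step: step 7

Abbreviations: TBS = tert-butyldimethylsilyl; Ar = 4-(tert-butyldimethylsilyloxy)-3-methoxyphenyl; ArCO = the corresponding benzoyl group.

Remark: aldehyde 1 (O-TBS-vanillin) is taken as a catalogue compound; otherwise it is one step from vanillin (TBSCl, imidazole).

Remark: of the two mirror-image forms of Rh2(PTTL)4, the route is written for the one that proves to give the (1S,5R,6R) enantiomer of 11.

## Route

Step 1
Reactants: 1 4-(tert-butyldimethylsilyloxy)-3-methoxybenzaldehyde; 2 methyl 2-[bis(2,2,2-trifluoroethoxy)phosphoryl]acetate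
Product: 3 methyl (2Z)-3-Ar-prop-2-enoate
Conditions: KN(SiMe3)2, 18-crown-6, THF, −78 °C
Reagents that add atoms: none
Why: Still–Gennari variant of the Horner–Wadsworth–Emmons olefination: with the electron-poor bis(trifluoroethyl) phosphonate and a crown-ether-separated potassium ion the kinetic syn adduct collapses before it equilibrates, which should give the Z-cinnamate from an aromatic aldehyde.

Step 2
Reactants: 3 methyl (2Z)-3-Ar-prop-2-enoate
Product: 4 (2Z)-3-Ar-prop-2-en-1-ol
Conditions: i-Bu2AlH, CH2Cl2, −78 °C; aq. potassium sodium tartrate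
Reagents that add atoms: none
Why: 1,2-Reduction of the unsaturated ester by two hydride equivalents of i-Bu2AlH should give the allylic alcohol without touching the alkene geometry or the aryl silyl ether.

Step 3
Reactants: 1 4-(tert-butyldimethylsilyloxy)-3-methoxybenzaldehyde
Product: 5 4-(tert-butyldimethylsilyloxy)-3-methoxybenzoic acid
Conditions: NaClO2, NaH2PO4, 2-methylbut-2-ene, t-BuOH–THF–H2O, 0 °C → rt
Reagents that add atoms: sodium chlorite, [Na+].[O-]Cl=O
Why: Pinnick oxidation by chlorous acid; 2-methylbut-2-ene traps the hypochlorous acid that would chlorinate the electron-rich ring, and the phosphate buffer spares the aryl silyl ether.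

Step 4
Reactants: 5 4-(tert-butyldimethylsilyloxy)-3-methoxybenzoic acid; 6 Meldrum's acid (2,2-dimethyl-1,3-dioxane-4,6-dione)
Product: 7 5-[Ar(hydroxy)methylidene]-2,2-dimethyl-1,3-dioxane-4,6-dione
Conditions: EDC·HCl, DMAP, CH2Cl2, 0 °C → rt; cold aq. KHSO4 wash
Reagents that add atoms: none
Why: Carbodiimide activation gives an acylpyridinium ion that C-acylates the acidic methylene of 6 (acylation of Meldrum's acid); the product is isolated as its stable enol.

Step 5
Reactants: 7 5-[Ar(hydroxy)methylidene]-2,2-dimethyl-1,3-dioxane-4,6-dione; 4 (2Z)-3-Ar-prop-2-en-1-ol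
Product: 9 (2Z)-3-Ar-prop-2-en-1-yl 3-Ar-3-oxopropanoate, via aroylketene 8 (not isolated)
Conditions: toluene, 90 °C
Reagents that add atoms: none
Why: Thermal cycloreversion of the acyl Meldrum's acid releases acetone and CO2 and gives aroylketene 8, which adds the allylic alcohol to give the β-keto ester; the neutral medium preserves the Z alkene and the silyl ethers.

Step 6
Reactants: 9 (2Z)-3-Ar-prop-2-en-1-yl 3-Ar-3-oxopropanoate
Product: 10 (2Z)-3-Ar-prop-2-en-1-yl 2-diazo-3-Ar-3-oxopropanoate
Conditions: p-ABSA, Et3N, MeCN, 0 °C → rt
Reagents that add atoms: 4-acetamidobenzenesulfonyl azide (p-ABSA), CC(=O)Nc1ccc(cc1)S(=O)(=O)N=[N+]=[N-]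
Why: Regitz diazo transfer to the doubly activated methylene; triethylamine suffices for a β-keto ester and the sulfonamide by-product is removed by a wash.

Step 7
Reactants: 10 (2Z)-3-Ar-prop-2-en-1-yl 2-diazo-3-Ar-3-oxopropanoate
Product: 11 (1S,5R,6R)-1-(ArCO)-6-Ar-3-oxabicyclo[3.1.0]hexan-2-one (Ar on C6 endo, cis to C4)
Conditions: Rh2(PTTL)4 (1 mol%) of the sense that gives (1S,5R,6R)-11, CH2Cl2, high dilution, rt → 40 °C
Reagents that add atoms: none
Why: Loss of N2 from 10 at an axial site of the dirhodium tetracarboxylate gives an electrophilic acceptor/acceptor rhodium carbene, which adds to the tethered Z alkene in a concerted, asynchronous (2+1) step. The closest known reaction type is the intramolecular cyclopropanation of allyl α-diazo-β-keto esters, allyl diazomalonates and allyl cyanodiazoacetates to 3-oxabicyclo[3.1.0]hexan-2-ones, including enantioselective versions with chiral dirhodium carboxylates. The lactone closes in a 5-exo sense (carbene carbon to the proximal alkene carbon, the benzylic carbon left outside the five-membered ring), and the cyclopropane closes as the three-membered ring of the same cheletropic addition. C5 and C6 are set relative to each other by the Z geometry, which the suprafacial addition transfers unchanged, so the aryl group ends cis to C4 (endo); C1 follows from the obligatory cis fusion; the absolute sense of all three comes from the alkene face left open by the chiral pocket of the tert-leucinate ligands. The step needs chemoselectivity for the alkene over the electron-rich arenes and over attack by the keto oxygen, which the five-atom tether secures, and enantioface selectivity, for which a Z alkene is the favourable case because one approach pushes its aryl group against the ligand wall. Low catalyst loading and moderate temperature should keep the Lewis-acidic rhodium from opening the strained endo product.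

Step 8
Reactants: 11 (1S,5R,6R)-1-(ArCO)-6-Ar-3-oxabicyclo[3.1.0]hexan-2-one
Product: 12 (3S,4R)-3-(ArCO)-4-[(S)-Ar(hydroxy)methyl]oxolan-2-one
Conditions: Sc(OTf)3 (10 mol%), MeCN–H2O 9:1, 0 °C → rt
Reagents that add atoms: water, O
Why: Lewis-acid-catalysed nucleophilic ring opening of a donor–acceptor cyclopropane (homo-conjugate addition): trivalent scandium binds the keto lactone and polarises the C1–C6 bond, and water attacks the benzylic carbon anti to the departing C1, which turns the endo centre into the (S)-carbinol. The enolate is protonated to the 3,4-trans keto lactone, the stable arrangement at this freely enolisable carbon; aryl silyl ethers tolerate Sc(OTf)3/water and no alkyl silyl ether is present yet.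

Step 9
Reactants: 12 (3S,4R)-3-(ArCO)-4-[(S)-Ar(hydroxy)methyl]oxolan-2-one
Product: 13 (3S,4R)-3-(ArCO)-4-[(S)-Ar(tert-butyldimethylsilyloxy)methyl]oxolan-2-one
Conditions: TBSCl, imidazole, DMF, 0 °C → rt
Reagents that add atoms: tert-butyldimethylsilyl chloride, CC(C)(C)[Si](C)(C)Cl
Why: Silylation of the only free hydroxyl; capping O7 at once removes hemiketal formation with the ketone and translactonisation, and leaves the two carbonyl groups as the only chelating pair for step 10.

Step 10
Reactants: 13 (3S,4R)-3-(ArCO)-4-[(S)-Ar(tert-butyldimethylsilyloxy)methyl]oxolan-2-one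
Product: 14 (3S,4R)-3-[(S)-Ar(hydroxy)methyl]-4-[(S)-Ar(tert-butyldimethylsilyloxy)methyl]oxolan-2-one
Conditions: Zn(BH4)2, Et2O–THF, −40 → 0 °C
Reagents that add atoms: none
Why: Chelation-controlled reduction of an α-substituted β-keto ester, here an α-aroyl lactone: zinc bridges the ketone and lactone carbonyl oxygens and hydride reaches the ketone face next to the small H3, away from ring carbon C4, which should give the (S)-carbinol and repeat on this side the C7/C8 relation made in step 8. Zn(BH4)2 leaves lactone and silyl ethers alone, and C3 is no longer flanked by two carbonyl groups afterwards, so it keeps its trans configuration.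

Step 11
Reactants: 14 (3S,4R)-3-[(S)-Ar(hydroxy)methyl]-4-[(S)-Ar(tert-butyldimethylsilyloxy)methyl]oxolan-2-one
Product: 15 (3S,4R)-3,4-bis[(S)-Ar(tert-butyldimethylsilyloxy)methyl]oxolan-2-one
Conditions: TBSOTf, 2,6-lutidine, CH2Cl2, −78 → 0 °C
Reagents that add atoms: tert-butyldimethylsilyl trifluoromethanesulfonate, CC(C)(C)[Si](C)(C)OS(=O)(=O)C(F)(F)F
Why: The hindered secondary benzylic alcohol is silylated by the reactive triflate with a non-nucleophilic base; both carbinol oxygens are now masked before any primary hydroxyl exists.

Step 12
Reactants: 15 (3S,4R)-3,4-bis[(S)-Ar(tert-butyldimethylsilyloxy)methyl]oxolan-2-one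
Product: 16 (2R,3R)-2,3-bis[(S)-Ar(tert-butyldimethylsilyloxy)methyl]butane-1,4-diol
Conditions: LiBH4, THF (MeOH 1 equiv), 0 °C → rt
Reagents that add atoms: none
Why: Reduction of the lactone to the 1,4-diol by LiBH4, which leaves aryl and alkyl silyl ethers alone; no stereocentre is touched and the product regains C2 symmetry.

Step 13
Reactants: 16 (2R,3R)-2,3-bis[(S)-Ar(tert-butyldimethylsilyloxy)methyl]butane-1,4-diol
Product: 18 (3R,4R)-3,4-bis[(S)-Ar(tert-butyldimethylsilyloxy)methyl]oxolane, via monotosylate 17 (not isolated)
Conditions: TsCl, pyridine, DMAP (cat.), 0 → 50 °C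
Reagents that add atoms: none
Why: Sulfonylation of one of the two homotopic primary hydroxyls and 5-exo-tet displacement by the other (intramolecular Williamson-type etherification, helped by the 2,3-disubstitution). The silylated carbinol oxygens cannot compete, and an amine base in place of a metal alkoxide avoids 1,3-silyl migration.

Step 14
Reactants: 18 (3R,4R)-3,4-bis[(S)-Ar(tert-butyldimethylsilyloxy)methyl]oxolane
Product: 19 (3R,4R)-3,4-bis[(S)-hydroxy(4-hydroxy-3-methoxyphenyl)methyl]oxolane
Conditions: TBAF, AcOH, THF, 0 °C → rt
Reagents that add atoms: none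
Why: Fluoride cleaves the two aryl and the two benzylic silyl ethers in one operation; acetic acid buffers the phenoxides so that the p-hydroxybenzylic alcohols are neither ionised nor eliminated to quinone methides.

## Compound list

1 | 4-(tert-butyldimethylsilyloxy)-3-methoxybenzaldehyde | COc1cc(C=O)ccc1O[Si](C)(C)C(C)(C)C | starting material
2 | methyl 2-[bis(2,2,2-trifluoroethoxy)phosphoryl]acetate | COC(=O)CP(=O)(OCC(F)(F)F)OCC(F)(F)F | starting material
3 | methyl (2Z)-3-[4-(tert-butyldimethylsilyloxy)-3-methoxyphenyl]prop-2-enoate | COC(=O)/C=C\c1ccc(O[Si](C)(C)C(C)(C)C)c(OC)c1 | intermediate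
4 | (2Z)-3-[4-(tert-butyldimethylsilyloxy)-3-methoxyphenyl]prop-2-en-1-ol | OC/C=C\c1ccc(O[Si](C)(C)C(C)(C)C)c(OC)c1 | intermediate
5 | 4-(tert-butyldimethylsilyloxy)-3-methoxybenzoic acid | COc1cc(C(=O)O)ccc1O[Si](C)(C)C(C)(C)C | intermediate
6 | Meldrum's acid (2,2-dimethyl-1,3-dioxane-4,6-dione) | CC1(C)OC(=O)CC(=O)O1 | starting material
7 | 5-{[4-(tert-butyldimethylsilyloxy)-3-methoxyphenyl](hydroxy)methylidene}-2,2-dimethyl-1,3-dioxane-4,6-dione | CC1(C)OC(=O)C(=C(O)c2ccc(O[Si](C)(C)C(C)(C)C)c(OC)c2)C(=O)O1 | intermediate
8 | 3-[4-(tert-butyldimethylsilyloxy)-3-methoxyphenyl]-3-oxoprop-1-en-1-one (aroylketene) | O=C=CC(=O)c1ccc(O[Si](C)(C)C(C)(C)C)c(OC)c1 | intermediate (not isolated)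
9 | (2Z)-3-[4-(tert-butyldimethylsilyloxy)-3-methoxyphenyl]prop-2-en-1-yl 3-[4-(tert-butyldimethylsilyloxy)-3-methoxyphenyl]-3-oxopropanoate | O=C(CC(=O)c1ccc(O[Si](C)(C)C(C)(C)C)c(OC)c1)OC/C=C\c1ccc(O[Si](C)(C)C(C)(C)C)c(OC)c1 | intermediate
10 | (2Z)-3-[4-(tert-butyldimethylsilyloxy)-3-methoxyphenyl]prop-2-en-1-yl 2-diazo-3-[4-(tert-butyldimethylsilyloxy)-3-methoxyphenyl]-3-oxopropanoate | [N-]=[N+]=C(C(=O)c1ccc(O[Si](C)(C)C(C)(C)C)c(OC)c1)C(=O)OC/C=C\c1ccc(O[Si](C)(C)C(C)(C)C)c(OC)c1 | intermediate
11 | (1S,5R,6R)-1-[4-(tert-butyldimethylsilyloxy)-3-methoxybenzoyl]-6-[4-(tert-butyldimethylsilyloxy)-3-methoxyphenyl]-3-oxabicyclo[3.1.0]hexan-2-one | O=C1OC[C@@H]2[C@H](c3ccc(O[Si](C)(C)C(C)(C)C)c(OC)c3)[C@]12C(=O)c1ccc(O[Si](C)(C)C(C)(C)C)c(OC)c1 | intermediate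
12 | (3S,4R)-3-[4-(tert-butyldimethylsilyloxy)-3-methoxybenzoyl]-4-{(S)-[4-(tert-butyldimethylsilyloxy)-3-methoxyphenyl](hydroxy)methyl}oxolan-2-one | O=C1OC[C@H]([C@H](O)c2ccc(O[Si](C)(C)C(C)(C)C)c(OC)c2)[C@H]1C(=O)c1ccc(O[Si](C)(C)C(C)(C)C)c(OC)c1 | intermediate
13 | (3S,4R)-3-[4-(tert-butyldimethylsilyloxy)-3-methoxybenzoyl]-4-{(S)-(tert-butyldimethylsilyloxy)[4-(tert-butyldimethylsilyloxy)-3-methoxyphenyl]methyl}oxolan-2-one | O=C1OC[C@H]([C@H](O[Si](C)(C)C(C)(C)C)c2ccc(O[Si](C)(C)C(C)(C)C)c(OC)c2)[C@H]1C(=O)c1ccc(O[Si](C)(C)C(C)(C)C)c(OC)c1 | intermediate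
14 | (3S,4R)-3-{(S)-[4-(tert-butyldimethylsilyloxy)-3-methoxyphenyl](hydroxy)methyl}-4-{(S)-(tert-butyldimethylsilyloxy)[4-(tert-butyldimethylsilyloxy)-3-methoxyphenyl]methyl}oxolan-2-one | O=C1OC[C@H]([C@H](O[Si](C)(C)C(C)(C)C)c2ccc(O[Si](C)(C)C(C)(C)C)c(OC)c2)[C@H]1[C@H](O)c1ccc(O[Si](C)(C)C(C)(C)C)c(OC)c1 | intermediate
15 | (3S,4R)-3,4-bis{(S)-(tert-butyldimethylsilyloxy)[4-(tert-butyldimethylsilyloxy)-3-methoxyphenyl]methyl}oxolan-2-one | O=C1OC[C@H]([C@H](O[Si](C)(C)C(C)(C)C)c2ccc(O[Si](C)(C)C(C)(C)C)c(OC)c2)[C@H]1[C@H](O[Si](C)(C)C(C)(C)C)c1ccc(O[Si](C)(C)C(C)(C)C)c(OC)c1 | intermediate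
16 | (2R,3R)-2,3-bis{(S)-(tert-butyldimethylsilyloxy)[4-(tert-butyldimethylsilyloxy)-3-methoxyphenyl]methyl}butane-1,4-diol | OC[C@H]([C@H](O[Si](C)(C)C(C)(C)C)c1ccc(O[Si](C)(C)C(C)(C)C)c(OC)c1)[C@H](CO)[C@H](O[Si](C)(C)C(C)(C)C)c1ccc(O[Si](C)(C)C(C)(C)C)c(OC)c1 | intermediate
17 | (2R,3R)-4-hydroxy-2,3-bis{(S)-(tert-butyldimethylsilyloxy)[4-(tert-butyldimethylsilyloxy)-3-methoxyphenyl]methyl}butyl 4-methylbenzenesulfonate | OC[C@H]([C@H](O[Si](C)(C)C(C)(C)C)c1ccc(O[Si](C)(C)C(C)(C)C)c(OC)c1)[C@H](COS(=O)(=O)c1ccc(C)cc1)[C@H](O[Si](C)(C)C(C)(C)C)c1ccc(O[Si](C)(C)C(C)(C)C)c(OC)c1 | intermediate (not isolated)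
18 | (3R,4R)-3,4-bis{(S)-(tert-butyldimethylsilyloxy)[4-(tert-butyldimethylsilyloxy)-3-methoxyphenyl]methyl}oxolane | COc1cc([C@@H](O[Si](C)(C)C(C)(C)C)[C@H]2COC[C@@H]2[C@H](O[Si](C)(C)C(C)(C)C)c2ccc(O[Si](C)(C)C(C)(C)C)c(OC)c2)ccc1O[Si](C)(C)C(C)(C)C | intermediate
19 | (3R,4R)-3,4-bis[(S)-hydroxy(4-hydroxy-3-methoxyphenyl)methyl]oxolane | COc1cc([C@@H](O)[C@H]2COC[C@@H]2[C@H](O)c2ccc(O)c(OC)c2)ccc1O | target

## Step count and uncertain steps

Total: 14 steps. Longest linear sequence: 12 steps (steps 1, 2, 5–14 from aldehyde 1; the branch through steps 3 and 4 is equally long).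

**Step 7 (key step).**
- What may go wrong: weak enantioface discrimination. An acceptor/acceptor rhodium carbene is very electrophilic, its transition state is early and it feels the chiral ligands only weakly. In addition, the Lewis-acidic catalyst may start to open or ring-expand the strained, strongly polarised product.
- Fallback (from alcohol 4 and aldehyde 1, back at 11): split the task so that the same two bonds and the same two rings are formed from an acceptor-only carbene, the class for which Z-allylic esters are the best-behaved substrates. Alcohol 4 is converted with glyoxylic acid chloride tosylhydrazone (PhNMe2, then Et3N) into (2Z)-3-Ar-prop-2-en-1-yl 2-diazoacetate F1. The dirhodium carboxamidate Rh2(5R-MEPY)4 (or its mirror image) cyclises F1 to (1S,5R,6S)-6-Ar-3-oxabicyclo[3.1.0]hexan-2-one F2. F2 is deprotonated at the bridgehead carbon with LiN(SiMe3)2 at −78 °C and added to aldehyde 1, giving the carbinol (1S,5R,6R)-1-[Ar(hydroxy)methyl]-6-Ar-3-oxabicyclo[3.1.0]hexan-2-one F3 as a mixture of carbinol epimers. Dess–Martin oxidation of F3 gives 11.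

**Step 8.**
- What may go wrong: ionisation of the C1–C6 bond ahead of backside attack. The p-silyloxyaryl group stabilises a benzylic cation, which can lead to unselective capture by water, endo-to-exo epimerisation of the cyclopropane, or ring expansion by the ketone oxygen.
- Fallback (from 11, back at 12): let the ketone oxygen open the ring on purpose. Anhydrous Sc(OTf)3 in CH2Cl2 should bring about the Cloke–Wilson rearrangement to the dihydrofuran (3aR,4S)-4,6-di-Ar-3a,4-dihydro-1H,3H-furo[3,4-c]furan-1-one F4. In F4 the aryl group on the sp3 carbon settles on the convex face, trans to the lactone methylene. This is the same C7 configuration that backside attack gives, and it is reached even after ionisation because the closure is reversible. Hydrolysis of the enol ether in dilute aqueous acid cleaves the O–C7′ bond only and gives 12.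

**Step 9.**
- What may go wrong: slow silylation of the hindered carbinol while the base promotes lactone migration onto O7, enol silylation, or hemiketal closure.
- Fallback (from 12, back at 15): change the order. Reduce 12 directly with Zn(BH4)2, which drains the open-chain ketone out of any ring–chain equilibrium, to (3S,4R)-3,4-bis[(S)-Ar(hydroxy)methyl]oxolan-2-one F5. Silylate both carbinols of F5 together with TBSOTf/2,6-lutidine to reach 15. This saves a step, at the price of a free O7–H near the zinc chelate.

**Step 10.**
- What may go wrong: poor facial selectivity, if the zinc chelate is not formed cleanly and an open, Felkin-type transition state competes, which would give the 7′-epimer.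
- Fallback (from 13, back at 14): replace substrate control by reagent control. A Corey–Bakshi–Shibata reduction with the (R)-2-methyl-oxazaborolidine and catecholborane in toluene at low temperature, with the aryl group as the larger ketone substituent, should deliver the (S)-carbinol whatever the chelate does. No compound outside the list is made (F0).

## Further compounds

F1 | step 7 | (2Z)-3-[4-(tert-butyldimethylsilyloxy)-3-methoxyphenyl]prop-2-en-1-yl 2-diazoacetate | [N-]=[N+]=CC(=O)OC/C=C\c1ccc(O[Si](C)(C)C(C)(C)C)c(OC)c1
F2 | step 7 | (1S,5R,6S)-6-[4-(tert-butyldimethylsilyloxy)-3-methoxyphenyl]-3-oxabicyclo[3.1.0]hexan-2-one | O=C1OC[C@@H]2[C@H](c3ccc(O[Si](C)(C)C(C)(C)C)c(OC)c3)[C@H]12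
F3 | step 7 | (1S,5R,6R)-1-{[4-(tert-butyldimethylsilyloxy)-3-methoxyphenyl](hydroxy)methyl}-6-[4-(tert-butyldimethylsilyloxy)-3-methoxyphenyl]-3-oxabicyclo[3.1.0]hexan-2-one (carbinol epimers) | O=C1OC[C@@H]2[C@H](c3ccc(O[Si](C)(C)C(C)(C)C)c(OC)c3)[C@]12C(O)c1ccc(O[Si](C)(C)C(C)(C)C)c(OC)c1
F4 | step 8 | (3aR,4S)-4,6-bis[4-(tert-butyldimethylsilyloxy)-3-methoxyphenyl]-3a,4-dihydro-1H,3H-furo[3,4-c]furan-1-one | O=C1OC[C@H]2C1=C(c3ccc(O[Si](C)(C)C(C)(C)C)c(OC)c3)O[C@@H]2c4ccc(O[Si](C)(C)C(C)(C)C)c(OC)c4
F5 | step 9 | (3S,4R)-3,4-bis{(S)-[4-(tert-butyldimethylsilyloxy)-3-methoxyphenyl](hydroxy)methyl}oxolan-2-one | O=C1OC[C@H]([C@H](O)c2ccc(O[Si](C)(C)C(C)(C)C)c(OC)c2)[C@H]1[C@H](O)c1ccc(O[Si](C)(C)C(C)(C)C)c(OC)c1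
F0 | step 10 | none | none
A1 | alternative 1 | (E)-but-2-enedioyl bis(bornane-10,2-sultam) | O=C(/C=C/C(=O)N1[C@H]2C[C@@H]3CC[C@@]2(CS1(=O)=O)C3(C)C)N1[C@H]2C[C@@H]3CC[C@@]2(CS1(=O)=O)C3(C)C
A2 | alternative 1 | chloromethyl (trimethylsilyl)methyl ether | C[Si](C)(C)COCCl
A3 | alternative 1 | (3R,4R)-oxolane-3,4-dicarbonyl bis(bornane-10,2-sultam) | O=C([C@H]1COC[C@@H]1C(=O)N1[C@H]2C[C@@H]3CC[C@@]2(CS1(=O)=O)C3(C)C)N1[C@H]2C[C@@H]3CC[C@@]2(CS1(=O)=O)C3(C)C
A4 | alternative 1 | (3R,4R)-3,4-bis[4-(tert-butyldimethylsilyloxy)-3-methoxybenzoyl]oxolane | O=C([C@H]1COC[C@@H]1C(=O)c1ccc(O[Si](C)(C)C(C)(C)C)c(OC)c1)c1ccc(O[Si](C)(C)C(C)(C)C)c(OC)c1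
A5 | alternative 2 | (2Z,4Z)-1,6-bis{[3-methoxy-4-(triisopropylsilyloxy)phenyl]methoxy}hexa-2,4-diene | COc1cc(COC/C=C\C=C/COCc2ccc(O[Si](C(C)C)(C(C)C)C(C)C)c(OC)c2)ccc1O[Si](C(C)C)(C(C)C)C(C)C
A6 | alternative 2 | (1S,2S,3S,4S)-1,4-bis[3-methoxy-4-(triisopropylsilyloxy)phenyl]-2,3-divinylbutane-1,4-diol | COc1cc([C@@H](O)[C@@H](C=C)[C@H](C=C)[C@H](O)c2ccc(O[Si](C(C)C)(C(C)C)C(C)C)c(OC)c2)ccc1O[Si](C(C)C)(C(C)C)C(C)C
A7 | alternative 3 | ethyl 2-[(2E)-3-(4-hydroxy-3-methoxyphenyl)prop-2-enamido]propanoate (one enantiomer; auxiliary stereochemistry not shown) | COc1cc(/C=C/C(=O)NC(C)C(=O)OCC)ccc1O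
A8 | alternative 3 | exo,exo-4,8-bis(4-hydroxy-3-methoxyphenyl)-3,7-dioxabicyclo[3.3.0]octane-2,6-dione | COc1cc([C@H]2OC(=O)[C@H]3[C@@H]2C(=O)O[C@@H]3c2ccc(O)c(OC)c2)ccc1O
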